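Slowness is what a repeat of this flask has to reckon with: electrophile and nucleophile give the target, and after 60.0 min the earlier runs still show 86.3% to 86.8% of their electrophile.

all flasks: electrophile 10 mM
- elm: nucleophile 25 mM; free base 3.6 mM; protic impurity 0.20 mM; run made earlier
- maple: nucleophile 25 mM; free base 9.3 mM; protic impurity 0.20 mM; run made earlier
- noon: nucleophile 25.0 mM; free base 3.00 mM; protic impurity 0.200 mM; time 2.0 h
- dusk: nucleophile 25.0 mM; free base 4.50 mM; protic impurity 0.200 mM; time 2.0 h
- spring: nucleophile 25.0 mM; free base 6.80 mM; protic impurity 0.200 mM; time 2.0 h

| run | time / min | electrophile / % | target / % |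
|---|---|---|---|
| elm | 12.0 | 97.7 | 2.8 |
| elm | 25.0 | 95.2 | 6.0 |
| elm | 40.0 | 91.6 | 9.6 |
| elm | 50.0 | 89.3 | 11.6 |
| elm | 60.0 | 86.8 | 13.1 |
| maple | 12.0 | 97.5 | 3.9 |
| maple | 25.0 | 93.4 | 5.7 |
| maple | 40.0 | 90.9 | 9.2 |
| maple | 50.0 | 88.5 | 12.1 |
| maple | 60.0 | 86.3 | 13.9 |

(each reading ± 0.5 percentage points)

- part of the electrophile that has reacted at the end, noon
- part of the electrophile that has reacted at the end, dusk
- part of the electrophile that has reacted at the end, spring
- what raising the concentration of free base from its lowest to its highest value here does to the part of the electrophile that has reacted (changes below 5 percentage points count as none) (it falls / it rises / no change)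



The readings hold an oddity. The maple run carries 2.58 times the free base of the elm run, yet at 60.0 min the electrophile stands at 86.8% in elm and 86.3% in maple, a gap of 0.5 percentage points against a scatter of 0.5 points per reading. So I take free base out of the rate over this range and average those two last readings. With the nucleophile charged at 25.0 mM against 10 mM of electrophile, I treat the loss as pseudo-first-order. That gives 6.92 h for τ, the electrophile lifetime: elapsed time divided by the natural logarithm of charged over remaining electrophile. Over 2.0 h, τ gives me 25.1% reacted in noon, dusk and spring alike.

One danger remains, and I would watch it. Should each reacted electrophile cost one free base, and the impurity its own share, noon needs 2.71 mM, which is 0.290 mM less than its 3.00 mM.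

The forecast gave 24.5%, 26% and 26% for noon, dusk and spring, with no change as its trend: “The spread should stay under 5 points”.

The flasks give 24.1%, 24.1% and 24.1%, a change of 0.0056 points across the free base range, so the trend is no change; my reckoning stands 1 point high.

    nucleophile + acid set free ⇌ protonated nucleophile, settled at all times (K = 8600 M⁻¹)
    electrophile + nucleophile → acid set free + target (k = 0.102 M⁻¹ min⁻¹)
    electrophile + acid set free → side product (k = 0.846 M⁻¹ min⁻¹)
    acid set free + free base ⇌ salt of the base (K = 4.35 × 10⁵ M⁻¹, k = 6.38 M⁻¹ min⁻¹)
    protic impurity + free base → quenched reagent (k = 81.5 M⁻¹ min⁻¹)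

Noon has not come to rest at 2.0 h: 76% of its electrophile remains and free base stands at 93% of its charge, with 2.37 mM of protonated nucleophile against 0.0147 mM of salt of the base. Left ten times as long, to 20.0 h, noon reaches 82.8% reacted where τ gives 94.4%, and 17.2% of the charged electrophile and 39.6% of the charged nucleophile are still there.

A neighbouring flask is like dusk but holds 10 mM of nucleophile. If the loss scales with nucleophile, τ stretches to 17.3 h, which gives 10.9% reacted at 2.0 h; the flask gives 10.4%.

Readings and results were generated by integration on assumed constants; the scatter is artificial.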